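**Retrosynthetic overview**
1. 2,3,6-Tribromoindole ⇐ C3 bromination (NBS) of 2,6-dibromoindole ⇐ 6-bromooxindole by lactam-to-2-bromoindole conversion (POBr3).
2. 6-Bromooxindole ⇐ nitro reduction and lactamisation of 2-(4-bromo-2-nitrophenyl)acetic acid.
3. That acid ⇐ oxidative decarboxylation (H2O2) of the arylpyruvate; its benzylic C–C(=O) bond is the key disconnection, a crossed Claisen condensation of 4-bromo-2-nitrotoluene with diethyl oxalate.
4. Ring order: the brominated benzene ring is bought; the five-membered N-ring is closed in step 3 and aromatised in step 4; C6–Br comes with the starting material, C2–Br and C3–Br go on last.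

Assumption: the target has no stereocentre (it is achiral), so no stereocontrol is needed and the SMILES is taken as written.

**Route**

Step 1
Reactants: 1 4-bromo-2-nitrotoluene; 2 diethyl oxalate
Product: 3 ethyl 3-(4-bromo-2-nitrophenyl)-2-oxopropanoate
Conditions: KOEt (1.1 equiv), Et2O/EtOH, 0 °C → rt, 24 h; then cold 1 M HCl
Reagents that add atoms: none
Why: The ortho-nitro group makes the benzylic CH3 acidic enough for ethoxide, and the resulting carbanion acylates the non-enolisable diester in a crossed Claisen condensation (Reissert condensation) driven by formation of the stabilised potassium enolate; the aryl bromide is meta to the nitro group and inert, and no stereocentre is formed.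

Step 2
Reactants: 3 ethyl 3-(4-bromo-2-nitrophenyl)-2-oxopropanoate
Product: 5 2-(4-bromo-2-nitrophenyl)acetic acid, via sodium 3-(4-bromo-2-nitrophenyl)-2-oxopropanoate 4 (not isolated)
Conditions: 2 M aq NaOH, 0 °C; 30% H2O2, 5 °C → rt; then HCl to pH 1
Reagents that add atoms: hydrogen peroxide, OO
Why: Saponification gives the α-keto carboxylate, and hydroperoxide adds to the ketone and fragments with loss of CO2 (oxidative decarboxylation of an α-keto acid) to give the arylacetic acid, leaving the nitro group and the aryl bromide untouched.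

Step 3
Reactants: 5 2-(4-bromo-2-nitrophenyl)acetic acid
Product: 7 6-bromoindolin-2-one, via 2-(2-amino-4-bromophenyl)acetic acid 6 (not isolated)
Conditions: Fe powder (5 equiv), AcOH, 90 °C, 2 h
Reagents that add atoms: none
Why: Béchamp-type iron reduction takes the nitro group to the aniline without hydrodebromination, and the aniline lactamises spontaneously onto the ortho acetic acid chain in hot AcOH (reductive cyclisation to the oxindole).

Step 4
Reactants: 7 6-bromoindolin-2-one
Product: 9 2,6-dibromo-1H-indole, via 6-bromo-3H-indol-2-yl phosphorodibromidate 8 (not isolated)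
Conditions: POBr3 (1.3 equiv), ClCH2CH2Cl, 80 °C, 30 min; then imidazole (1.2 equiv), 80 °C, 2 h; ice-water quench
Reagents that add atoms: phosphoryl bromide, O=P(Br)(Br)Br
Why: O-Phosphorylation of the lactam gives an imidoyl phosphate that undergoes addition–elimination by bromide at C2 and tautomerises to the aromatic indole (dehydroxy-bromination of a lactam, Vilsmeier-type activation), with imidazole buffering the acid that would otherwise oligomerise the 2-bromoindole.

Step 5
Reactants: 9 2,6-dibromo-1H-indole
Product: 10 2,3,6-tribromo-1H-indole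
Conditions: NBS (1.0 equiv), DMF, 0 °C, 1 h, dark
Reagents that add atoms: N-bromosuccinimide, O=C1CCC(=O)N1Br
Why: Electrophilic aromatic substitution goes to C3, the most nucleophilic and only free pyrrole position, while the benzo ring is deactivated by bromine, so one equivalent at 0 °C gives clean monobromination.

**Compound list**
1 | 4-bromo-2-nitrotoluene (4-bromo-1-methyl-2-nitrobenzene) | Cc1ccc(Br)cc1[N+](=O)[O-] | starting material
2 | diethyl oxalate | CCOC(=O)C(=O)OCC | starting material
3 | ethyl 3-(4-bromo-2-nitrophenyl)-2-oxopropanoate | CCOC(=O)C(=O)Cc1ccc(Br)cc1[N+](=O)[O-] | intermediate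
4 | sodium 3-(4-bromo-2-nitrophenyl)-2-oxopropanoate | [Na+].[O-]C(=O)C(=O)Cc1ccc(Br)cc1[N+](=O)[O-] | intermediate
5 | 2-(4-bromo-2-nitrophenyl)acetic acid | OC(=O)Cc1ccc(Br)cc1[N+](=O)[O-] | intermediate
6 | 2-(2-amino-4-bromophenyl)acetic acid | Nc1cc(Br)ccc1CC(=O)O | intermediate
7 | 6-bromoindolin-2-one (6-bromooxindole) | O=C1Cc2ccc(Br)cc2N1 | intermediate
8 | 6-bromo-3H-indol-2-yl phosphorodibromidate | O=P(Br)(Br)OC1=Nc2cc(Br)ccc2C1 | intermediate
9 | 2,6-dibromo-1H-indole | Brc1cc2ccc(Br)cc2[nH]1 | intermediate
10 | 2,3,6-tribromo-1H-indole | Brc1ccc2c(Br)c(Br)[nH]c2c1 | target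

**Step count and risks**
Total steps: 5. Longest linear sequence: 5.

Steps most likely to fail:

Step 4 (lactam to 2-bromoindole). 2-Haloindoles are acid-labile and the POBr3 reaction can give modest yields. The fallback sets out from 3 and comes back to the route at 10. Compound 3 is reduced with Fe in AcOH/EtOH at 80 °C, and the aniline condenses onto the ketone (Reissert indole synthesis) to give ethyl 6-bromo-1H-indole-2-carboxylate F1. Saponification (NaOH, EtOH/H2O, reflux) gives 6-bromo-1H-indole-2-carboxylic acid F2, and copper-mediated protodecarboxylation (Cu powder, quinoline, 220 °C) gives 6-bromo-1H-indole F3. NaH/PhSO2Cl (THF, 0 °C) gives 6-bromo-1-(phenylsulfonyl)-1H-indole F4, and Br2 in CH2Cl2 at 0 °C brominates C3 to give 3,6-dibromo-1-(phenylsulfonyl)-1H-indole F5. LDA (THF, −78 °C) removes the sulfonyl-acidified C2–H without Br/Li exchange, and BrCl2C–CCl2Br traps the anion as 2,3,6-tribromo-1-(phenylsulfonyl)-1H-indole F6. TBAF (THF, 60 °C) cleaves the N–S bond and delivers 10.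

Step 5 (C3 bromination of the free NH indole). Over-bromination or oxidative decomposition of the electron-rich, unprotected 2-bromoindole is possible, and the product is light- and acid-sensitive. The fallback sets out from 9 and comes back at 10. Boc2O with catalytic DMAP (MeCN, rt) gives tert-butyl 2,6-dibromo-1H-indole-1-carboxylate F7, a bench-stable carbamate. NBS in DMF at rt (or Br2 in CH2Cl2) brominates the tamed ring at C3 to give tert-butyl 2,3,6-tribromo-1H-indole-1-carboxylate F8, which can be purified by chromatography or crystallisation. TFA/CH2Cl2 at 0 °C removes the carbamate and gives 10.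

Step 1 (Claisen condensation). Deprotonation of the nitrotoluene is an unfavourable, moisture-sensitive equilibrium and the conversion can stall. The fallback sets out from 1 and comes back at 5. Condensation of 1 with Me2NCH(OMe)2 and pyrrolidine (DMF, 110 °C) gives (E)-1-[2-(4-bromo-2-nitrophenyl)ethenyl]pyrrolidine F9. Hydrolysis of the enamine (2 M HCl, THF, rt) gives 2-(4-bromo-2-nitrophenyl)acetaldehyde F10. Pinnick oxidation (NaClO2, NaH2PO4, 2-methyl-2-butene, t-BuOH/H2O) gives 5, which re-enters the route at step 3.

**Further compounds**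
F1 | step 4 | ethyl 6-bromo-1H-indole-2-carboxylate | CCOC(=O)c1cc2ccc(Br)cc2[nH]1
F2 | step 4 | 6-bromo-1H-indole-2-carboxylic acid | OC(=O)c1cc2ccc(Br)cc2[nH]1
F3 | step 4 | 6-bromo-1H-indole | Brc1ccc2cc[nH]c2c1
F4 | step 4 | 6-bromo-1-(phenylsulfonyl)-1H-indole | O=S(=O)(c1ccccc1)n1ccc2ccc(Br)cc21
F5 | step 4 | 3,6-dibromo-1-(phenylsulfonyl)-1H-indole | O=S(=O)(c1ccccc1)n1cc(Br)c2ccc(Br)cc21
F6 | step 4 | 2,3,6-tribromo-1-(phenylsulfonyl)-1H-indole | O=S(=O)(c1ccccc1)n1c(Br)c(Br)c2ccc(Br)cc21
F7 | step 5 | tert-butyl 2,6-dibromo-1H-indole-1-carboxylate | CC(C)(C)OC(=O)n1c(Br)cc2ccc(Br)cc21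
F8 | step 5 | tert-butyl 2,3,6-tribromo-1H-indole-1-carboxylate | CC(C)(C)OC(=O)n1c(Br)c(Br)c2ccc(Br)cc21
F9 | step 1 | (E)-1-[2-(4-bromo-2-nitrophenyl)ethenyl]pyrrolidine | [O-][N+](=O)c1cc(Br)ccc1/C=C/N1CCCC1
F10 | step 1 | 2-(4-bromo-2-nitrophenyl)acetaldehyde | O=CCc1ccc(Br)cc1[N+](=O)[O-]
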